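## Retrosynthetic overview

1. Target 25 ⇐ deprotection of 24 ⇐ radical 1,2-acyl shift in cyclobutanone 22: C15 moves from C14 to C8, so the four-membered ring C13–C14–C15–C16 becomes ring D (C8–C14–C13–C16–C15).
2. 22 ⇐ [2+2] cycloaddition of chloro(methyl)ketene to the C13=C14 silyl enol ether 19 ⇐ conjugate selenation of enone lactone 18 (C8–SePh is the radical precursor).
3. 18 ⇐ Robinson annulation (Michael addition, aldol condensation) of α-keto δ-lactone 14 with methyl vinyl ketone (ring C, C9) ⇐ C10 alkylation of ring A enone 9 with ethyl 2-(bromomethyl)acrylate, oxidative cleavage, lactonisation.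
4. 9 ⇐ asymmetric copper hydride reduction/hydroxymethylation and dehydrogenation of enone 4 ⇐ 4,4-dimethylcyclohexane-1,3-dione. Ring order: A, δ-lactone, C, cyclobutanone, D.
5. Enabling feature: ring D is a 3-hydroxycyclopentanone in which C8 is α to both the lactone carbonyl C7 and the ketone C15, and the C13 carbinol is β to C15. C13–O, C14, C15=O and C16 therefore map onto a ketene/enol ether cyclobutanone, and C8, next to C14, can carry the radical that accepts C15.

Key step: step 13

Remarks on the chemistry: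
- Numbering: ent-kaurane numbering is used throughout. Ring A = C1 (ketone), C2=C3, C4 (gem-dimethyl), C5, C10 (spiro carbon); C6 = CH2OH carbon on C5; C20 = OCH2 on C10; C7 = lactone carbonyl on C8; ring C = C8, C9, C11, C12, C13, C14; ring D = C8, C14, C13, C16, C15 (C15 ketone, C17 methyl on C16).
- Assumption: (R)-DTBM-SEGPHOS is taken, by analogy with copper hydride reductions of other 3-substituted cyclohexenones, to give the 3S ketone needed for C5; the ligand antipode would be used if the sense is reversed.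
- Compound 14 is drawn as the α-keto lactone; it should exist largely as its C8 enol.

## Route

Step 1
Reactants: 1 4,4-dimethylcyclohexane-1,3-dione
Product: 2 3-ethoxy-6,6-dimethylcyclohex-2-en-1-one
Conditions: EtOH, TsOH·H2O (cat.), PhMe, reflux, azeotropic removal of water
Reagents that add atoms: ethanol CCO
Why: Acid-catalysed vinylogous ester formation should occur at the carbonyl remote from the gem-dimethyl group, leaving the neopentyl carbonyl free for the next step.

Step 2
Reactants: 2 3-ethoxy-6,6-dimethylcyclohex-2-en-1-one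
Product: 4 3-[(methoxymethoxy)methyl]-4,4-dimethylcyclohex-2-en-1-one, via tertiary carbinol 3 (not isolated)
Conditions: Bu3SnCH2OCH2OMe, n-BuLi, THF, −78 °C; add 2, −78 → 0 °C; then 1 M HCl, 0 °C
Reagents that add atoms: tributyl[(methoxymethoxy)methyl]stannane CCCC[Sn](CCCC)(CCCC)COCOC
Why: Stork–Danheiser alkylative transposition, in which the α-alkoxymethyllithium from tin–lithium exchange adds 1,2 to the vinylogous ester and acid hydrolysis relocates the enone, puts the protected C6 carbon next to the gem-dimethyl carbon without creating a stereocentre.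

Step 3
Reactants: 4 3-[(methoxymethoxy)methyl]-4,4-dimethylcyclohex-2-en-1-one
Product: 6 (2R,3S)-2-(hydroxymethyl)-3-[(methoxymethoxy)methyl]-4,4-dimethylcyclohexan-1-one, via silyl enol ether 5 (not isolated)
Conditions: Cu(OAc)2·H2O (3 mol %), (R)-DTBM-SEGPHOS (3 mol %), (EtO)2MeSiH, PhMe, 0 °C → rt; then 37% aq. HCHO, Yb(OTf)3 (10 mol %), THF, rt
Reagents that add atoms: formaldehyde C=O
Why: Copper hydride-catalysed asymmetric conjugate reduction sets C5 under ligand control and gives the regiodefined silyl enol ether, which undergoes a Mukaiyama aldol hydroxymethylation at C10 anti to the C5 substituent; the C10 configuration is inconsequential because C10 is enolised again in step 6.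

Step 4
Reactants: 6 (2R,3S)-2-(hydroxymethyl)-3-[(methoxymethoxy)methyl]-4,4-dimethylcyclohexan-1-one
Product: 7 (2R,3S)-2-({[tert-butyl(dimethyl)silyl]oxy}methyl)-3-[(methoxymethoxy)methyl]-4,4-dimethylcyclohexan-1-one
Conditions: TBSCl, imidazole, DMF, rt
Reagents that add atoms: tert-butyl(chloro)dimethylsilane CC(C)(C)[Si](C)(C)Cl
Why: Standard silylation of the primary C20 alcohol should suppress retro-aldol and β-elimination during the two enolisations that follow.

Step 5
Reactants: 7 (2R,3S)-2-({[tert-butyl(dimethyl)silyl]oxy}methyl)-3-[(methoxymethoxy)methyl]-4,4-dimethylcyclohexan-1-one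
Product: 9 (5S,6R)-6-({[tert-butyl(dimethyl)silyl]oxy}methyl)-5-[(methoxymethoxy)methyl]-4,4-dimethylcyclohex-2-en-1-one, via trimethylsilyl enol ether 8 (not isolated)
Conditions: LiN(i-Pr)2, THF, −78 °C; Me3SiCl; then Pd(OAc)2 (1.05 equiv), MeCN, rt
Reagents that add atoms: none
Why: Saegusa–Ito oxidation, in which kinetic deprotonation at the unhindered C2 methylene gives the less substituted silyl enol ether and Pd(OAc)2 dehydrogenates it, installs the C2=C3 enone and leaves C10 as the only enolisable position.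

Step 6
Reactants: 9 (5S,6R)-6-({[tert-butyl(dimethyl)silyl]oxy}methyl)-5-[(methoxymethoxy)methyl]-4,4-dimethylcyclohex-2-en-1-one; 10 ethyl 2-(bromomethyl)prop-2-enoate
Product: 11 ethyl 2-{[(1S,6R)-1-({[tert-butyl(dimethyl)silyl]oxy}methyl)-6-[(methoxymethoxy)methyl]-5,5-dimethyl-2-oxocyclohex-3-en-1-yl]methyl}prop-2-enoate
Conditions: LiN(i-Pr)2, THF, −78 °C; then 10, −78 → −40 °C
Reagents that add atoms: none
Why: Alkylation of the cross-conjugated lithium enolate with the very reactive allylic bromide creates the quaternary C10, and the electrophile should enter anti to the neighbouring C5 side chain so that C9 is trans and C20 cis to C6 as in the target.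

Step 7
Reactants: 11 ethyl 2-{[(1S,6R)-1-({[tert-butyl(dimethyl)silyl]oxy}methyl)-6-[(methoxymethoxy)methyl]-5,5-dimethyl-2-oxocyclohex-3-en-1-yl]methyl}prop-2-enoate
Product: 12 ethyl 3-[(1S,6R)-1-({[tert-butyl(dimethyl)silyl]oxy}methyl)-6-[(methoxymethoxy)methyl]-5,5-dimethyl-2-oxocyclohex-3-en-1-yl]-2-oxopropanoate
Conditions: OsO4 (2 mol %), NaIO4 (4 equiv), 2,6-lutidine, dioxane/H2O, rt
Reagents that add atoms: osmium tetroxide O=[Os](=O)(=O)=O (catalytic oxygen carrier); sodium periodate [Na+].[O-]I(=O)(=O)=O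
Why: Lemieux–Johnson cleavage should be chemoselective because OsO4 dihydroxylates the 1,1-disubstituted acrylate double bond much faster than the hindered cyclic enone, and periodate then cleaves the diol to the α-keto ester.

Step 8
Reactants: 12 ethyl 3-[(1S,6R)-1-({[tert-butyl(dimethyl)silyl]oxy}methyl)-6-[(methoxymethoxy)methyl]-5,5-dimethyl-2-oxocyclohex-3-en-1-yl]-2-oxopropanoate
Product: 14 (6S,11R)-11-[(methoxymethoxy)methyl]-10,10-dimethyl-2-oxaspiro[5.5]undec-8-ene-3,4,7-trione, via hydroxy keto ester 13 (not isolated)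
Conditions: 48% aq. HF, MeCN, 0 °C → rt; then pyridinium p-toluenesulfonate (cat.), PhH, 50 °C
Reagents that add atoms: none
Why: Desilylation frees the C20 alcohol, which should lactonise onto the activated α-keto ester (6-exo-trig acyl substitution) to give the spiro δ-lactone without touching a stereocentre.

Step 9
Reactants: 14 (6S,11R)-11-[(methoxymethoxy)methyl]-10,10-dimethyl-2-oxaspiro[5.5]undec-8-ene-3,4,7-trione; 15 but-3-en-2-one
Product: 16 (5S,6R,11R)-11-[(methoxymethoxy)methyl]-10,10-dimethyl-5-(3-oxobutyl)-2-oxaspiro[5.5]undec-8-ene-3,4,7-trione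
Conditions: 15 (1.5 equiv), Et3N (20 mol %), CH2Cl2, 0 °C → rt
Reagents that add atoms: none
Why: Michael addition of the enolised α-keto lactone through C9 should form the C9–C11 bond on the lactone face anti to the bulkier C5 arm of the spiro ring (gem-dimethyl carbon and C6 side chain), which is the natural C9 configuration.

Step 10
Reactants: 16 (5S,6R,11R)-11-[(methoxymethoxy)methyl]-10,10-dimethyl-5-(3-oxobutyl)-2-oxaspiro[5.5]undec-8-ene-3,4,7-trione
Product: 18 (5R,9S,10S)-6-(methoxymethoxy)-1,13-dioxo-15,16,17-trinor-6,7-seco-ent-kaura-2,8(14)-dien-7,20-olide, via aldol ketol 17 (not isolated)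
Conditions: TsOH·H2O (10 mol %), PhMe, 80 °C, molecular sieves (4 Å)
Reagents that add atoms: none
Why: Intramolecular aldol condensation (second half of a Robinson annulation) closes ring C by 6-(enolendo)-exo-trig attack of the methyl ketone enol on the highly electrophilic C8 keto group, the ketol dehydrates into conjugation with both carbonyls, and C9, now γ to the enone, can equilibrate to the epimer with C11 anti to the C5 arm.

Step 11
Reactants: 18 (5R,9S,10S)-6-(methoxymethoxy)-1,13-dioxo-15,16,17-trinor-6,7-seco-ent-kaura-2,8(14)-dien-7,20-olide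
Product: 19 (5R,8S,9S,10R)-6-(methoxymethoxy)-1-oxo-8-(phenylselanyl)-13-[(trimethylsilyl)oxy]-15,16,17-trinor-6,7-seco-ent-kaura-2,13-dien-7,20-olide
Conditions: PhSeSiMe3 (1.3 equiv), Me3SiOTf (5 mol %), CH2Cl2, −78 °C; Et3N quench, non-aqueous work-up
Reagents that add atoms: phenyl trimethylsilyl selenide C[Si](C)(C)[Se]c1ccccc1
Why: Silyl triflate-catalysed 1,4-addition of the silyl selenide to the doubly activated C8=C14 bond should place selenium axially at C8 (β to the ketone, giving the cis-fused lactone with Se cis to H-9) and trap the enolate regiospecifically as the C13=C14 silyl enol ether.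

Step 12
Reactants: 19 (5R,8S,9S,10R)-6-(methoxymethoxy)-1-oxo-8-(phenylselanyl)-13-[(trimethylsilyl)oxy]-15,16,17-trinor-6,7-seco-ent-kaura-2,13-dien-7,20-olide; 20 2-chloropropanoyl chloride
Product: 22 (5R,8S,9S,10R,13S,14S)-16-chloro-6-(methoxymethoxy)-1,15-dioxo-8-(phenylselanyl)-13-[(trimethylsilyl)oxy]-15(8→14)-abeo-6,7-seco-ent-kaur-2-en-7,20-olide, via chloro(methyl)ketene 21 (not isolated)
Conditions: 20 (3 equiv, slow addition), Et3N (3.5 equiv), hexane/CH2Cl2, 0 °C → rt
Reagents that add atoms: none
Why: Ketene–silyl enol ether [2+2] cycloaddition should occur on the convex face of the cis-fused bicycle (cis to H-9 and the angular selenide), with the ketene carbonyl carbon C15 bonding to the nucleophilic C14 and the CClMe carbon C16 to the oxygenated C13, which sets C13 and C14 while the C16 configuration is erased in step 13.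

Step 13
Reactants: 22 (5R,8S,9S,10R,13S,14S)-16-chloro-6-(methoxymethoxy)-1,15-dioxo-8-(phenylselanyl)-13-[(trimethylsilyl)oxy]-15(8→14)-abeo-6,7-seco-ent-kaur-2-en-7,20-olide
Product: 24 (5R,8S,9S,10S,13S,16R)-6-(methoxymethoxy)-1,15-dioxo-13-[(trimethylsilyl)oxy]-6,7-seco-ent-kaur-2-en-7,20-olide, via 16-chloro ketone 23 (not isolated)
Conditions: Bu3SnH (2.5 equiv) and AIBN (0.2 equiv) added by syringe pump over 8 h, PhH (0.005 M), 80 °C
Reagents that add atoms: none
Why: Proposed new method: Bu3Sn• abstracts the phenylselanyl group from C8 and the resulting tertiary α-lactone radical adds to the adjacent strained carbonyl C15 (3-exo-trig), after which β-scission of the C15–C14 bond of the alkoxy radical completes a 1,2-acyl shift from C14 to C8; the C14 radical and the C16–Cl bond are then reduced by the stannane. The closest known reaction type is the Dowd–Beckwith ring expansion (radical 1,2-acyl shift of an alkyl radical onto a neighbouring cyclic ketone, also used on cyclobutanones), from which this step differs in that the attacking radical is ester-stabilised and lies in ring C, so that release of cyclobutanone strain has to drive it. No new ring is closed by cyclisation: the four-membered ring C13–C14–C15–C16 becomes the five-membered ring D (C8–C14–C13–C16–C15) through the 3-exo-trig addition/β-scission pair, and the bicyclo[3.2.1]octane results because C8 and C13 are already linked through C9–C11–C12. The quaternary C8 is set by suprafacial delivery of C15 on the face that carries the cis-fused cyclobutanone (cis to H-9), independent of the C8–Se configuration, and C16 by hydrogen-atom transfer to the α-keto radical from the exo face (methyl endo). The step needs the acyl shift to outrun both hydrogen transfer to the C8 radical and opening of the cyclobutane toward C13, which a low stationary stannane concentration and the high electrophilicity of the strained carbonyl should secure; β-scission toward C16 is not expected because it would leave a cyclopropanone.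

Step 14
Reactants: 24 (5R,8S,9S,10S,13S,16R)-6-(methoxymethoxy)-1,15-dioxo-13-[(trimethylsilyl)oxy]-6,7-seco-ent-kaur-2-en-7,20-olide
Product: 25 (5R,8S,9S,10S,13S,16R)-6,13-dihydroxy-1,15-dioxo-6,7-seco-ent-kaur-2-en-7,20-olide (CNP0533761.1)
Conditions: 3 M HCl (aq)/THF 1:3, rt
Reagents that add atoms: none
Why: Acidic hydrolysis should cleave the tertiary silyl ether and the methoxymethyl acetal, while the bridgehead β-hydroxy ketone cannot dehydrate, the spiro δ-lactone tolerates dilute acid, and any enolisation toward C16 should reprotonate from the exo face to return the same epimer.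

## Compound list

1 | 4,4-dimethylcyclohexane-1,3-dione | CC1(C)CCC(=O)CC1=O | starting material
2 | 3-ethoxy-6,6-dimethylcyclohex-2-en-1-one | CCOC1=CC(=O)C(C)(C)CC1 | intermediate
3 | 3-ethoxy-1-[(methoxymethoxy)methyl]-6,6-dimethylcyclohex-2-en-1-ol (racemic, present as lithium alkoxide) | CCOC1=CC(O)(COCOC)C(C)(C)CC1 | intermediate (not isolated)
4 | 3-[(methoxymethoxy)methyl]-4,4-dimethylcyclohex-2-en-1-one | COCOCC1=CC(=O)CCC1(C)C | intermediate
5 | diethoxy(methyl){[(3S)-3-[(methoxymethoxy)methyl]-4,4-dimethylcyclohex-1-en-1-yl]oxy}silane | CCO[Si](C)(OCC)OC1=C[C@H](COCOC)C(C)(C)CC1 | intermediate (not isolated)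
6 | (2R,3S)-2-(hydroxymethyl)-3-[(methoxymethoxy)methyl]-4,4-dimethylcyclohexan-1-one | OC[C@@H]1C(=O)CCC(C)(C)[C@H]1COCOC | intermediate
7 | (2R,3S)-2-({[tert-butyl(dimethyl)silyl]oxy}methyl)-3-[(methoxymethoxy)methyl]-4,4-dimethylcyclohexan-1-one | CC(C)(C)[Si](C)(C)OC[C@@H]1C(=O)CCC(C)(C)[C@H]1COCOC | intermediate
8 | tert-butyl({(1R,6S)-6-[(methoxymethoxy)methyl]-5,5-dimethyl-2-[(trimethylsilyl)oxy]cyclohex-2-en-1-yl}methoxy)dimethylsilane | CC(C)(C)[Si](C)(C)OC[C@@H]1C(O[Si](C)(C)C)=CCC(C)(C)[C@H]1COCOC | intermediate (not isolated)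
9 | (5S,6R)-6-({[tert-butyl(dimethyl)silyl]oxy}methyl)-5-[(methoxymethoxy)methyl]-4,4-dimethylcyclohex-2-en-1-one | CC(C)(C)[Si](C)(C)OC[C@@H]1C(=O)C=CC(C)(C)[C@H]1COCOC | intermediate
10 | ethyl 2-(bromomethyl)prop-2-enoate | CCOC(=O)C(=C)CBr | starting material
11 | ethyl 2-{[(1S,6R)-1-({[tert-butyl(dimethyl)silyl]oxy}methyl)-6-[(methoxymethoxy)methyl]-5,5-dimethyl-2-oxocyclohex-3-en-1-yl]methyl}prop-2-enoate | CCOC(=O)C(=C)C[C@]1(CO[Si](C)(C)C(C)(C)C)C(=O)C=CC(C)(C)[C@H]1COCOC | intermediate
12 | ethyl 3-[(1S,6R)-1-({[tert-butyl(dimethyl)silyl]oxy}methyl)-6-[(methoxymethoxy)methyl]-5,5-dimethyl-2-oxocyclohex-3-en-1-yl]-2-oxopropanoate | CCOC(=O)C(=O)C[C@]1(CO[Si](C)(C)C(C)(C)C)C(=O)C=CC(C)(C)[C@H]1COCOC | intermediate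
13 | ethyl 3-[(1S,6R)-1-(hydroxymethyl)-6-[(methoxymethoxy)methyl]-5,5-dimethyl-2-oxocyclohex-3-en-1-yl]-2-oxopropanoate | CCOC(=O)C(=O)C[C@]1(CO)C(=O)C=CC(C)(C)[C@H]1COCOC | intermediate (not isolated)
14 | (6S,11R)-11-[(methoxymethoxy)methyl]-10,10-dimethyl-2-oxaspiro[5.5]undec-8-ene-3,4,7-trione | O=C1C[C@]2(COC1=O)C(=O)C=CC(C)(C)[C@H]2COCOC | intermediate
15 | but-3-en-2-one (methyl vinyl ketone) | CC(=O)C=C | starting material
16 | (5S,6R,11R)-11-[(methoxymethoxy)methyl]-10,10-dimethyl-5-(3-oxobutyl)-2-oxaspiro[5.5]undec-8-ene-3,4,7-trione | CC(=O)CC[C@@H]1C(=O)C(=O)OC[C@]12C(=O)C=CC(C)(C)[C@H]2COCOC | intermediate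
17 | 8-hydroxy-6-(methoxymethoxy)-1,13-dioxo-15,16,17-trinor-6,7-seco-ent-kaur-2-en-7,20-olide (C8 carbinol epimers) | O=C1CC2(O)C(=O)OC[C@]3(C(=O)C=CC(C)(C)[C@H]3COCOC)[C@@H]2CC1 | intermediate (not isolated)
18 | (5R,9S,10S)-6-(methoxymethoxy)-1,13-dioxo-15,16,17-trinor-6,7-seco-ent-kaura-2,8(14)-dien-7,20-olide | O=C1C=C2C(=O)OC[C@]3(C(=O)C=CC(C)(C)[C@H]3COCOC)[C@@H]2CC1 | intermediate
19 | (5R,8S,9S,10R)-6-(methoxymethoxy)-1-oxo-8-(phenylselanyl)-13-[(trimethylsilyl)oxy]-15,16,17-trinor-6,7-seco-ent-kaura-2,13-dien-7,20-olide (Se cis to H-9) | c1ccccc1[Se][C@]23C=C(O[Si](C)(C)C)CC[C@H]2[C@]1(COC3=O)C(=O)C=CC(C)(C)[C@H]1COCOC | intermediate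
20 | 2-chloropropanoyl chloride (racemic) | CC(Cl)C(Cl)=O | starting material
21 | chloro(methyl)ketene (2-chloroprop-1-en-1-one) | CC(Cl)=C=O | intermediate (not isolated)
22 | (5R,8S,9S,10R,13S,14S)-16-chloro-6-(methoxymethoxy)-1,15-dioxo-8-(phenylselanyl)-13-[(trimethylsilyl)oxy]-15(8→14)-abeo-6,7-seco-ent-kaur-2-en-7,20-olide (cyclobutanone C13–C14–C15–C16 cis-fused to ring C on the face of H-9; C16 epimers) | c1ccccc1[Se][C@]23[C@@H]4C(=O)C(C)(Cl)[C@]4(O[Si](C)(C)C)CC[C@H]2[C@]1(COC3=O)C(=O)C=CC(C)(C)[C@H]1COCOC | intermediate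
23 | (5R,8S,9S,10S,13S)-16-chloro-6-(methoxymethoxy)-1,15-dioxo-13-[(trimethylsilyl)oxy]-6,7-seco-ent-kaur-2-en-7,20-olide (C16 epimers) | CC1(Cl)C(=O)[C@]23C[C@@]1(O[Si](C)(C)C)CC[C@H]2[C@]1(COC3=O)C(=O)C=CC(C)(C)[C@H]1COCOC | intermediate (not isolated)
24 | (5R,8S,9S,10S,13S,16R)-6-(methoxymethoxy)-1,15-dioxo-13-[(trimethylsilyl)oxy]-6,7-seco-ent-kaur-2-en-7,20-olide | C[C@H]1C(=O)[C@]23C[C@@]1(O[Si](C)(C)C)CC[C@H]2[C@]1(COC3=O)C(=O)C=CC(C)(C)[C@H]1COCOC | intermediate
25 | (5R,8S,9S,10S,13S,16R)-6,13-dihydroxy-1,15-dioxo-6,7-seco-ent-kaur-2-en-7,20-olide (CNP0533761.1) | C[C@H]1C(=O)[C@]23C[C@@]1(O)CC[C@H]2[C@]1(COC3=O)C(=O)C=CC(C)(C)[C@H]1CO | target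

## Step count and risks

Total step count: 14. Longest linear sequence: 14 steps (1 → 25).

Steps most likely to fail:

1. Step 13 (Proposed new method). Hydrogen-atom transfer to the C8 radical may occur before the acyl shift. The cyclobutane may also open between C14 and C13, because the C8 radical is a cyclobutylcarbinyl radical and C13 carries oxygen. In either case ring D would not form. The fallback uses known chemistry and closes ring D instead of expanding it. It sets out from 18. 1,2-Addition of the lithium enolate of ethyl propanoate (LiN(i-Pr)2, THF, −78 °C) to the C13 ketone on the face cis to H-9 should give the tertiary β-hydroxy ester, ethyl 13-hydroxy-6-(methoxymethoxy)-1-oxo-6,7:8,15-diseco-ent-kaura-2,8(14)-dien-7,20-olid-15-oate F1. Silylation (Me3SiOTf, 2,6-lutidine) should give its trimethylsilyl ether F2. Conjugate reduction of the unsaturated lactone with LiBH(s-Bu)3 would generate the C8 lactone enolate, which closes ring D by Dieckmann acylation on the ethyl ester (5-exo-trig) and, after kinetic protonation at C16 from the exo face, comes back to the route at 24.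

2. Step 12. C-acylation or desilylation of the hindered silyl enol ether by the acid chloride, or ketene dimerisation, may outrun the cycloaddition, and the facial preference may be weakened by the angular selenide. The fallback sets out from 19 and uses dichloroketene (Cl3CCOCl, Zn–Cu couple, Et2O), the ketene most reactive toward silyl enol ethers, and introduces the methyl group after the ring expansion. The cycloaddition should give the 16,16-dichloro-17-nor analogue of 22, F3. The conditions of step 13 with excess Bu3SnH would expand the ring and remove both chlorines to give the 17-nor analogue of 24, F4. Methylation of its only enolisable position (LiN(i-Pr)2, MeI) from the exo face should give the 16-epimer of 24, F5. Deprotonation and kinetic protonation from the exo face would turn the methyl group endo and come back to the route at 24.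

3. Step 11. Selenium adds reversibly to a fully substituted β-carbon, so the adduct may revert to 18, selenium may go to C14 instead, and the trimethylsilyl enol ether may be lost on handling. The fallback sets out from 18 and separates the two events. Conjugate reduction with the copper hydride hexamer [(Ph3P)CuH]6 in the presence of Me3SiCl should give the cis-fused silyl enol ether with hydrogen at C8, 6-(methoxymethoxy)-1-oxo-13-[(trimethylsilyl)oxy]-15,16,17-trinor-6,7-seco-ent-kaura-2,13-dien-7,20-olide F6. Deprotonation of the lactone α-position (LiN(i-Pr)2, THF, −78 °C) and selenenylation with PhSeBr from the convex face would then come back to the route at 19.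

Further compounds
F1 | step 13 | ethyl 13-hydroxy-6-(methoxymethoxy)-1-oxo-6,7:8,15-diseco-ent-kaura-2,8(14)-dien-7,20-olid-15-oate (C16 epimers) | CCOC(=O)C(C)[C@@]1(O)C=C2C(=O)OC[C@]3(C(=O)C=CC(C)(C)[C@H]3COCOC)[C@@H]2CC1
F2 | step 13 | 13-O-trimethylsilyl ether of F1 | CCOC(=O)C(C)[C@@]1(O[Si](C)(C)C)C=C2C(=O)OC[C@]3(C(=O)C=CC(C)(C)[C@H]3COCOC)[C@@H]2CC1
F3 | step 12 | 16,16-dichloro-6-(methoxymethoxy)-1,15-dioxo-8-(phenylselanyl)-13-[(trimethylsilyl)oxy]-17-nor-15(8→14)-abeo-6,7-seco-ent-kaur-2-en-7,20-olide | c1ccccc1[Se][C@]23[C@@H]4C(=O)C(Cl)(Cl)[C@]4(O[Si](C)(C)C)CC[C@H]2[C@]1(COC3=O)C(=O)C=CC(C)(C)[C@H]1COCOC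
F4 | step 12 | 6-(methoxymethoxy)-1,15-dioxo-13-[(trimethylsilyl)oxy]-17-nor-6,7-seco-ent-kaur-2-en-7,20-olide | C1C(=O)[C@]23C[C@@]1(O[Si](C)(C)C)CC[C@H]2[C@]1(COC3=O)C(=O)C=CC(C)(C)[C@H]1COCOC
F5 | step 12 | 16-epimer of 24 (methyl exo) | C[C@@H]1C(=O)[C@]23C[C@@]1(O[Si](C)(C)C)CC[C@H]2[C@]1(COC3=O)C(=O)C=CC(C)(C)[C@H]1COCOC
F6 | step 11 | 6-(methoxymethoxy)-1-oxo-13-[(trimethylsilyl)oxy]-15,16,17-trinor-6,7-seco-ent-kaura-2,13-dien-7,20-olide (H-8 cis to H-9) | C[Si](C)(C)OC1=C[C@@H]2C(=O)OC[C@]3(C(=O)C=CC(C)(C)[C@H]3COCOC)[C@@H]2CC1
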